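- Time on the clock was not what I reckoned with in this flask: I multiplied it by the charge of free catalyst and called the result the exposure, E, which for the flask is 900 µM·s, the exposure I then carried through.

| flask | substrate | coupling partner | free catalyst | remark | time |
|---|---|---|---|---|---|
| winter | 5 mM | 5.5 mM | 7 µM | run made earlier |  |
| noon | 5 mM | 5.5 mM | 11 µM | run made earlier |  |
| summer | 5 mM | 2.8 mM | 5 µM | run made earlier |  |
| flask | 5.0 mM | 5.50 mM | 5.0 µM |  | 3.0 min |

| run | time / s | substrate / % | product / % |
|---|---|---|---|
| winter | 10.0 | 64.9 | 15.4 |
| winter | 15.0 | 56.5 | 25.0 |
| winter | 30.0 | 39.0 | 41.1 |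
| winter | 50.0 | 27.1 | 58.0 |
| winter | 60.0 | 22.0 | 63.2 |
| winter | 80.0 | 16.6 | 73.1 |
| winter | 120 | 9.1 | 85.2 |
| noon | 15.0 | 46.0 | 36.9 |
| noon | 30.0 | 26.9 | 55.5 |
| noon | 50.0 | 16.4 | 73.9 |
| noon | 60.0 | 13.4 | 77.4 |
| noon | 80.0 | 8.3 | 86.5 |
| noon | 90.0 | 5.8 | 88.6 |
| noon | 120 | 4.3 | 95.3 |
| summer | 10.0 | 70.6 | 13.3 |
| summer | 15.0 | 61.5 | 16.8 |
| summer | 30.0 | 47.8 | 31.1 |
| summer | 60.0 | 34.4 | 46.4 |
| summer | 120 | 30.6 | 56.4 |

(standard deviation of a reading: 1 percentage point)

- the reaction counts as stopped when no species that holds the substrate changes by six tenths of a point or more over the second half of the time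
- what has gone from substrate into another species counts as reacted, even if it can come back

* why nothing more happens at 3.0 min, or that something still does (all of the substrate has reacted / forward and back rates have come level / the coupling partner has run out first / no working catalyst is left / it is still moving)
* how much of the substrate has reacted by 3.0 min
* how much product there is at 3.0 min, in percent of the substrate charged

- My bench rule was that, at fixed charges of substrate and coupling partner, equal E gives equal readings, and one pair of readings agreed with it: noon at 50.0 s and winter at 80.0 s stood at 550 µM·s and 560 µM·s, only 0.00783 apart in decimal logarithm, and they read 73.9% and 73.1% of product, a gap within the scatter of 1 percentage point.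
- The border appeared in the ratio ρ of coupling partner to substrate charged: summer had ρ = 0.560, below 1, and at 600 µM·s, more exposure than that winter reading, it read less product, 56.4%, so I took the coupling partner as the limiting reagent there and product as stopping near ρ.
- This flask had ρ = 1.10, above 1, so I kept the rule, and I interpolated in the logarithm of E between noon's readings at 80.0 s and 90.0 s, which gave 0.191 of the way, hence 92.2% reacted and 86.9% product.
- Winter at 60.0 s, at 420 µM·s or about half of the flask's E, had read 63.2% of product against the 86.9% I reckoned for the end of the flask, so I judged the flask still moving over its second half of the time.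
- The forecast, holding that “the rate scales with catalyst × time”, gave 92% reacted, 87% product and it is still moving.
- The flask gave 92.1% reacted and 87.4% product, and it is still moving, a share having changed by 22 points over the second half of the time. The conversion moved by 5 points at 3.84 µM of free catalyst with the time held, and at 2.28 min with the catalyst held, and those settings have nearly equal exposures, 691 µM·s and 684 µM·s.

    coupling partner + free catalyst → catalyst intermediate A (k = 33300 L mol⁻¹ s⁻¹)
    substrate + catalyst intermediate A → catalyst intermediate B (k = 3820 L mol⁻¹ s⁻¹)
    catalyst intermediate B → free catalyst + product (k = 170 s⁻¹)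
    substrate ⇌ dormant form (K = 0.470, k = 0.0249 s⁻¹)

- In the neighbour flask with 3.3 mM of coupling partner, E stayed at 900 µM·s, but ρ was 0.660, past the border, so I expected product to stop near 66.0%; that neighbour gave 66.0% of product, with 0% of its coupling partner left.

(The runs are simulated from invented constants; scatter was added.)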